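Ring B (C1–C9–C5–C6–C7–C8) is closed at C5–C6. C5 lies between the C4 and C9 carbonyls, C6 is an unactivated methylene and C7 bears a carbon chain. A C5 radical therefore adds to the end carbon (C6) of a 1,1-dimethylallyl arm on C1, and the C7 radical that forms takes up an allyl group. One operation makes C5–C6 and C7–allyl, closes ring B and sets C5 and C7 from C1. The precursor is a 2-bromo-2-lavandulylcyclohexane-1,3-dione whose C1 already carries the aroyl and 1,1-dimethylallyl groups. Its lavandulyl trisubstituted alkene is masked as an epoxide, because it would otherwise capture the C5 radical 5-exo.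

Key step: step 12

Remarks on the chemistry (conventions, one assumption, design points)
- Atom labels: the bicyclo[3.3.1]nonane numbering of the target is used throughout, also for the monocyclic precursors. C1 is the aroyl bridgehead, C2 the enol carbon, C4 a ketone, C5 the lavandulyl bridgehead, C8 the gem-dimethyl carbon and C9 the bridging ketone. Ring A is C1–C2–C3–C4–C5–C9 and ring B is C1–C9–C5–C6–C7–C8.
- Lav = 5-methyl-2-(prop-1-en-2-yl)hex-4-en-1-yl with the spatial arrangement of (S)-lavandulol. It is written (2R) once bound to a ring carbon, a change of priorities only.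
- epoxy-Lav = Lav with its 4,5-alkene as the epoxide (both epimers at the epoxide CH). Ar = 3,4-bis(triisopropylsilyloxy)phenyl.
- Assumption: commercial lavandulol is the racemate, so the (S)-alcohol is secured by enzymatic resolution.
- Masking of the lavandulyl alkene: with a free Lav group the C5 radical is a hex-5-enyl radical (C5–C1′–C2′–C3′–C4′=C5′). Its 5-exo closure onto the electron-rich alkene would outrun the bridging 6-endo closure, so this alkene is an epoxide while the radical is alive. The carbon skeleton is unchanged.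
- Two-stage radical step: an allyl donor present from the start would intercept the electrophilic C5 radical. The ring is therefore closed first by bromine-atom transfer, and the stannane is added afterwards in the same flask.
- Protecting group: triisopropylsilyl ethers guard the catechol, because alkoxide is present in several later steps.
- Centres that vanish later are formed as mixtures. These are C5 of the monocyclic bromides, the epoxide CH, C7 of the intermediate bromide and C2 of the boronate and alcohol. They are left undefined in the SMILES or drawn as one epimer.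

Step 1
Reactants: 1 (±)-lavandulol
Product: 2 (S)-lavandulol
Conditions: immobilised Candida antarctica lipase B, vinyl acetate, hexane, 25 °C, run past half conversion; chromatography
Reagents that add atoms: none
Why: Lipase-catalysed kinetic resolution by transesterification, in which this lipase is expected to acylate the (R)-alcohol faster, so that running past half conversion leaves the (S)-alcohol whose stereocentre becomes the lavandulyl stereocentre of the target unchanged.

Step 2
Reactants: 2 (S)-lavandulol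
Product: 3 (S)-lavandulyl iodide, (3S)-3-(iodomethyl)-2,6-dimethylhepta-1,5-diene
Conditions: PPh3, I2, imidazole, CH2Cl2, 0 °C to rt
Reagents that add atoms: iodine, II
Why: Appel-type iodination replaces the primary hydroxyl by SN2 at the CH2 carbon and leaves the neighbouring stereocentre untouched.

Step 3
Reactants: 4 1,5-dimethoxycyclohexa-1,4-diene; 3 (S)-lavandulyl iodide
Product: 6 2-Lav-cyclohexane-1,3-dione (enolised), via alkylated diene 5 (not isolated)
Conditions: 4, t-BuLi, THF, −78 °C; DMPU, 3, −78 to 0 °C; then 1 M HCl, THF, rt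
Reagents that add atoms: water, O
Why: The lithiated bis-enol ether is a masked C2 anion of cyclohexane-1,3-dione and is alkylated by SN2 at the carbon between the two enol ethers, which avoids the O-alkylation a dione enolate would give with an unactivated iodide, and aqueous acid then hydrolyses both enol ethers.

Step 4
Reactants: 6 2-Lav-cyclohexane-1,3-dione
Product: 7 3-methoxy-2-Lav-cyclohex-2-en-1-one
Conditions: Me3SiCHN2, MeOH/toluene, 0 °C to rt
Reagents that add atoms: (trimethylsilyl)diazomethane, C[Si](C)(C)C=[N+]=[N-]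
Why: O-Methylation of the acidic dione enol by diazomethane generated in the flask gives a single vinylogous ester (the two oxygens are equivalent) and blocks C5 for the enolate chemistry that follows.

Step 5
Reactants: 8 3,4-dihydroxybenzoic acid
Product: 10 3,4-bis(triisopropylsilyloxy)benzoic acid, via silyl ester 9 (not isolated)
Conditions: TIPSCl, imidazole, DMF, 40 °C; then AcOH, THF/H2O, rt
Reagents that add atoms: chlorotriisopropylsilane, CC(C)[Si](Cl)(C(C)C)C(C)C
Why: Silylation of both phenols and of the acid is followed by selective hydrolysis of the labile silyl ester, and the bulky silyl ethers are chosen because they withstand enolates and catalytic alkoxide.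

Step 6
Reactants: 10 3,4-bis(triisopropylsilyloxy)benzoic acid
Product: 11 1-[3,4-bis(triisopropylsilyloxy)benzoyl]-1H-benzotriazole
Conditions: 1H-benzotriazole, DCC, CH2Cl2, 0 °C to rt
Reagents that add atoms: 1H-benzotriazole, c1ccc2[nH]nnc2c1
Why: Carbodiimide coupling gives the N-acylbenzotriazole, a stable acyl donor that acylates ketone enolates on carbon.

Step 7
Reactants: 7 3-methoxy-2-Lav-cyclohex-2-en-1-one; 11 1-[3,4-bis(triisopropylsilyloxy)benzoyl]-1H-benzotriazole
Product: 12 6-(ArCO)-3-methoxy-2-Lav-cyclohex-2-en-1-one (C1–H epimers and enol)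
Conditions: LDA (2.1 equiv), THF, −78 °C; 11, −78 to −40 °C; aq. NH4Cl
Reagents that add atoms: none
Why: Kinetic α′-deprotonation of the vinylogous ester (Stork–Danheiser regiochemistry) and Claisen-type C-acylation at C1, the second equivalent of base taking up the acidic β-diketone; the new C1–H centre is enolisable and carries no stereochemical information.

Step 8
Reactants: 13 2-methylbut-3-en-2-ol
Product: 14 tert-butyl 2-methylbut-3-en-2-yl carbonate
Conditions: n-BuLi, THF, 0 °C; Boc2O, 0 °C to rt
Reagents that add atoms: di-tert-butyl dicarbonate, CC(C)(C)OC(=O)OC(=O)OC(C)(C)C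
Why: Acylation of the lithium alkoxide of the tertiary alcohol gives the allylic carbonate that serves as 1,1-dimethylallyl donor in step 9 and as prenyl donor in step 18.

Step 9
Reactants: 12 6-(ArCO)-3-methoxy-2-Lav-cyclohex-2-en-1-one; 14 tert-butyl 2-methylbut-3-en-2-yl carbonate
Product: 15 6-(ArCO)-3-methoxy-6-(2-methylbut-3-en-2-yl)-2-Lav-cyclohex-2-en-1-one, quaternary carbon (C1) configured as in the target
Conditions: [Ir(cod)Cl]2 (5 mol %), 4-(5H-dibenzo[b,f]azepin-5-yl)dinaphtho[2,1-d:1′,2′-f][1,3,2]dioxaphosphepine (20 mol %, enantiomer chosen for the required enolate face), THF, 40 °C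
Reagents that add atoms: none
Why: Proposed new method: oxidative addition of the iridium–phosphoramidite catalyst to 14 gives an η3-1,1-dimethylallyl complex of trivalent iridium and tert-butoxide, which deprotonates 12; the enolate attacks the more substituted allyl terminus, as iridium allyl complexes direct, forming C1–C8, and the chiral ligand selects the enolate face, so C1 is set under catalyst control independent of the remote lavandulyl centre (the sense of induction is to be established in a pilot run); the closest known reactions are the iridium-catalysed reverse prenylation of 3-substituted indoles, which also joins two fully substituted carbons, and the iridium-catalysed branched allylation of cyclic β-keto esters that creates quaternary α-carbons.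

Step 10
Reactants: 15 6-(ArCO)-3-methoxy-6-(2-methylbut-3-en-2-yl)-2-Lav-cyclohex-2-en-1-one
Product: 16 4-(ArCO)-4-(2-methylbut-3-en-2-yl)-2-Lav-cyclohexane-1,3-dione (enolised at C5)
Conditions: 2 M aq. HCl, THF, rt
Reagents that add atoms: water, O
Why: Acid hydrolysis of the vinylogous ester (addition of water at C4, loss of methanol) frees the 1,3-dione; acid is used because hydroxide could cleave the non-enolisable C1 diketone by a retro-Claisen reaction, and C1 is not affected.

Step 11
Reactants: 16 4-(ArCO)-4-(2-methylbut-3-en-2-yl)-2-Lav-cyclohexane-1,3-dione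
Product: 18 2-bromo-4-(ArCO)-4-(2-methylbut-3-en-2-yl)-2-(epoxy-Lav)cyclohexane-1,3-dione (C5 epimers), via bromide 17 (not isolated)
Conditions: NBS, CH2Cl2, 0 °C; then NaHCO3, mCPBA (1.0 equiv), −10 to 0 °C
Reagents that add atoms: N-bromosuccinimide, O=C1CCC(=O)N1Br; 3-chloroperbenzoic acid, OOC(=O)c1cccc(Cl)c1
Why: The dione enol, far more nucleophilic than any alkene present, is brominated at C5, and the Prilezhaev epoxidation that follows picks the most electron-rich, trisubstituted alkene; neither new centre needs control because both are erased later.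

Step 12
Reactants: 18 2-bromo-4-(ArCO)-4-(2-methylbut-3-en-2-yl)-2-(epoxy-Lav)cyclohexane-1,3-dione; 19 allyltributylstannane
Product: 21 7-exo-allyl-1-(ArCO)-8,8-dimethyl-5-(epoxy-Lav)bicyclo[3.3.1]nonane-4,9-dione, C1 C5 C7 as in the target, via bromide 20 (not isolated)
Conditions: dilauroyl peroxide (0.1 equiv, portions), PhCF3 (0.02 M), 80 °C; then 19 (5 equiv), AIBN (0.3 equiv, portions), 80 °C
Reagents that add atoms: none
Why: Proposed new method: undecyl radicals from the peroxide abstract bromine from 18, the planar, electrophilic C5 radical adds to the terminal carbon C6 of the 1,1-dimethylallyl arm and the secondary C7 radical takes bromine from a further molecule of 18 (atom-transfer chain to 20), after which tributyltin radicals generated from 19 and AIBN return 20 to the C7 radical, which is allylated by 19 in an SH2′ step that releases Bu3Sn•. The closest known reaction types are bromine-atom-transfer cyclisations of 2-halo-1,3-dicarbonyl compounds, oxidative 6-endo closures of 1,3-dicarbonyl radicals onto alkenyl arms that give bicyclo[3.3.1]nonan-9-ones, and the Keck allylation of secondary bromides; their union in one flask on this scaffold is new. Ring B closes 6-endo-trig, favoured because the C9 carbonyl lies inside the forming ring and because the alternative 5-exo carbon C7 is neopentyl, next to C8. C5 can bond only on the ring face that carries the C1 arm, so its configuration is dictated by C1; at C7 the endo face is shielded by ring A, so 19 is attacked from the exo face and the allyl group ends equatorial on ring B, cis to the C1 aroyl group. The step needs ring closure to precede every bimolecular capture of the C5 radical: in the first stage no allyl donor is present and the epoxide has removed the only alkene that could be reached 5-exo, so the stabilised radical can wait for the conformer with the arm axial, and both C5 epimers and both epoxide epimers of 18 converge on the same radical.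

Step 13
Reactants: 21 7-exo-allyl-1-(ArCO)-8,8-dimethyl-5-(epoxy-Lav)bicyclo[3.3.1]nonane-4,9-dione
Product: 22 7-exo-allyl-1-(ArCO)-8,8-dimethyl-5-Lav-bicyclo[3.3.1]nonane-4,9-dione
Conditions: Re2O7 (5 mol %), P(OPh)3, toluene, 100 °C
Reagents that add atoms: none
Why: Rhenium-catalysed oxygen-atom transfer from the epoxide to the phosphite (deoxygenation) restores the trisubstituted alkene under neutral conditions that leave the ketones, the allyl group and the silyl ethers alone, and both epoxide epimers give the same alkene.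

Step 14
Reactants: 22 7-exo-allyl-1-(ArCO)-8,8-dimethyl-5-Lav-bicyclo[3.3.1]nonane-4,9-dione
Product: 23 1-(ArCO)-8,8-dimethyl-7-exo-(3-methylbut-2-en-1-yl)-5-Lav-bicyclo[3.3.1]nonane-4,9-dione
Conditions: second-generation Grubbs catalyst RuCl2(=CHPh)(PCy3)(H2IMes) (5 mol %), 2-methylbut-2-ene/CH2Cl2, 40 °C
Reagents that add atoms: 2-methylbut-2-ene, CC=C(C)C
Why: Olefin cross-metathesis of the terminal allyl group with excess 2-methylbut-2-ene gives the prenyl group, the 1,1-disubstituted and trisubstituted alkenes of the Lav chain being far less reactive towards the ruthenium carbene.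

Step 15
Reactants: 23 1-(ArCO)-8,8-dimethyl-7-exo-(3-methylbut-2-en-1-yl)-5-Lav-bicyclo[3.3.1]nonane-4,9-dione
Product: 24 1-(ArCO)-8,8-dimethyl-7-exo-(3-methylbut-2-en-1-yl)-5-Lav-bicyclo[3.3.1]non-2-ene-4,9-dione
Conditions: LDA, THF, −78 °C; PhS(Cl)=N-t-Bu, −78 °C
Reagents that add atoms: none
Why: Mukaiyama dehydrogenation, in which C3 is the only enolisable position, its lithium enolate is sulfenylated by the sulfinimidoyl chloride and syn-elimination at low temperature gives the C2–C3 enone.

Step 16
Reactants: 24 1-(ArCO)-8,8-dimethyl-7-exo-(3-methylbut-2-en-1-yl)-5-Lav-bicyclo[3.3.1]non-2-ene-4,9-dione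
Product: 26 1-(ArCO)-2-hydroxy-8,8-dimethyl-7-exo-(3-methylbut-2-en-1-yl)-5-Lav-bicyclo[3.3.1]nonane-4,9-dione (C2 epimers), via boronate 25 (not isolated)
Conditions: CuCl (10 mol %), bis[2-(diphenylphosphino)phenyl] ether (10 mol %), NaOt-Bu (10 mol %), B2pin2, MeOH, THF, rt; then H2O2, pH 7 phosphate buffer, 0 °C
Reagents that add atoms: hydrogen peroxide, OO
Why: Copper-catalysed conjugate borylation places boron on the β-carbon C2 (as with 4,4-disubstituted cyclohexenones) and oxidation with retention turns C–B into C–OH; the peroxide is buffered so that a C2 alkoxide cannot trigger retro-aldol cleavage of C1–C2, and the C2 configuration is irrelevant.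

Step 17
Reactants: 26 1-(ArCO)-2-hydroxy-8,8-dimethyl-7-exo-(3-methylbut-2-en-1-yl)-5-Lav-bicyclo[3.3.1]nonane-4,9-dione
Product: 27 1-(ArCO)-2-hydroxy-8,8-dimethyl-7-exo-(3-methylbut-2-en-1-yl)-5-Lav-bicyclo[3.3.1]non-2-ene-4,9-dione (enol of the 2,4,9-trione)
Conditions: Dess–Martin periodinane, NaHCO3, CH2Cl2, 0 °C to rt
Reagents that add atoms: none
Why: Dess–Martin oxidation of the secondary alcohol under non-basic conditions gives the C2 ketone, and the resulting 2,4-dione rests as its enol.

Step 18
Reactants: 27 1-(ArCO)-2-hydroxy-8,8-dimethyl-7-exo-(3-methylbut-2-en-1-yl)-5-Lav-bicyclo[3.3.1]non-2-ene-4,9-dione; 14 tert-butyl 2-methylbut-3-en-2-yl carbonate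
Product: 28 1-(ArCO)-2-hydroxy-8,8-dimethyl-3,7-bis(3-methylbut-2-en-1-yl)-5-Lav-bicyclo[3.3.1]non-2-ene-4,9-dione
Conditions: Pd(PPh3)4 (5 mol %), 14 (1.05 equiv), THF, rt
Reagents that add atoms: none
Why: Tsuji–Trost allylation, in which zerovalent palladium ionises 14 to the η3-1,1-dimethylallyl complex and the soft dione enolate attacks its unsubstituted terminus, so the linear prenyl group is placed on C3, any O-allylated material being re-ionised and funnelled to the C-allylated product.

Step 19
Reactants: 28 1-(ArCO)-2-hydroxy-8,8-dimethyl-3,7-bis(3-methylbut-2-en-1-yl)-5-Lav-bicyclo[3.3.1]non-2-ene-4,9-dione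
Product: 29 (1S,5R,7S)-1-(3,4-dihydroxybenzoyl)-2-hydroxy-8,8-dimethyl-3,7-bis(3-methylbut-2-en-1-yl)-5-[(2R)-5-methyl-2-(prop-1-en-2-yl)hex-4-en-1-yl]bicyclo[3.3.1]non-2-ene-4,9-dione
Conditions: TBAF, AcOH, THF, 0 °C
Reagents that add atoms: none
Why: Fluoride cleaves the two aryl silyl ethers while acetic acid keeps the catechol and the enol protonated; no stereocentre is involved.

Compound list
1 | (±)-lavandulol, rac-5-methyl-2-(prop-1-en-2-yl)hex-4-en-1-ol | C=C(C)C(CO)CC=C(C)C | starting material
2 | (S)-lavandulol | C=C(C)[C@H](CC=C(C)C)CO | intermediate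
3 | (S)-lavandulyl iodide | C=C(C)[C@H](CC=C(C)C)CI | intermediate
4 | 1,5-dimethoxycyclohexa-1,4-diene | COC1=CCC=C(OC)C1 | starting material
5 | 1,5-dimethoxy-6-Lav-cyclohexa-1,4-diene (not isolated) | C=C(C)[C@H](CC=C(C)C)CC1C(OC)=CCC=C1OC | intermediate
6 | 2-Lav-cyclohexane-1,3-dione | C=C(C)[C@H](CC=C(C)C)CC1C(=O)CCCC1=O | intermediate
7 | 3-methoxy-2-Lav-cyclohex-2-en-1-one | C=C(C)[C@H](CC=C(C)C)CC1=C(OC)CCCC1=O | intermediate
8 | 3,4-dihydroxybenzoic acid | OC(=O)c1ccc(O)c(O)c1 | starting material
9 | triisopropylsilyl 3,4-bis(triisopropylsilyloxy)benzoate (not isolated) | CC(C)[Si](C(C)C)(C(C)C)OC(=O)c1ccc(O[Si](C(C)C)(C(C)C)C(C)C)c(O[Si](C(C)C)(C(C)C)C(C)C)c1 | intermediate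
10 | 3,4-bis(triisopropylsilyloxy)benzoic acid | OC(=O)c1ccc(O[Si](C(C)C)(C(C)C)C(C)C)c(O[Si](C(C)C)(C(C)C)C(C)C)c1 | intermediate
11 | 1-[3,4-bis(triisopropylsilyloxy)benzoyl]-1H-benzotriazole | O=C(c1ccc(O[Si](C(C)C)(C(C)C)C(C)C)c(O[Si](C(C)C)(C(C)C)C(C)C)c1)n1nnc2ccccc12 | intermediate
12 | 6-(ArCO)-3-methoxy-2-Lav-cyclohex-2-en-1-one (C1–H epimers, enolisable) | C=C(C)[C@H](CC=C(C)C)CC1=C(OC)CCC(C(=O)c2ccc(O[Si](C(C)C)(C(C)C)C(C)C)c(O[Si](C(C)C)(C(C)C)C(C)C)c2)C1=O | intermediate
13 | 2-methylbut-3-en-2-ol | CC(C)(O)C=C | starting material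
14 | tert-butyl 2-methylbut-3-en-2-yl carbonate | CC(C)(C=C)OC(=O)OC(C)(C)C | intermediate
15 | 6-(ArCO)-3-methoxy-6-(2-methylbut-3-en-2-yl)-2-Lav-cyclohex-2-en-1-one, C1 as in the target | C=C(C)[C@H](CC=C(C)C)CC1=C(OC)CC[C@@](C(C)(C)C=C)(C(=O)c2ccc(O[Si](C(C)C)(C(C)C)C(C)C)c(O[Si](C(C)C)(C(C)C)C(C)C)c2)C1=O | intermediate
16 | 4-(ArCO)-4-(2-methylbut-3-en-2-yl)-2-Lav-cyclohexane-1,3-dione (enolised at C5) | C=C(C)[C@H](CC=C(C)C)CC1C(=O)CC[C@@](C(C)(C)C=C)(C(=O)c2ccc(O[Si](C(C)C)(C(C)C)C(C)C)c(O[Si](C(C)C)(C(C)C)C(C)C)c2)C1=O | intermediate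
17 | 2-bromo-4-(ArCO)-4-(2-methylbut-3-en-2-yl)-2-Lav-cyclohexane-1,3-dione (not isolated; both C5 epimers, one drawn) | C=C(C)[C@H](CC=C(C)C)C[C@@]1(Br)C(=O)CC[C@@](C(C)(C)C=C)(C(=O)c2ccc(O[Si](C(C)C)(C(C)C)C(C)C)c(O[Si](C(C)C)(C(C)C)C(C)C)c2)C1=O | intermediate
18 | 2-bromo-4-(ArCO)-4-(2-methylbut-3-en-2-yl)-2-(epoxy-Lav)cyclohexane-1,3-dione (both C5 epimers, one drawn; both epoxide epimers) | C=C(C)[C@H](CC3OC3(C)C)C[C@@]1(Br)C(=O)CC[C@@](C(C)(C)C=C)(C(=O)c2ccc(O[Si](C(C)C)(C(C)C)C(C)C)c(O[Si](C(C)C)(C(C)C)C(C)C)c2)C1=O | intermediate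
19 | allyltributylstannane | C=CC[Sn](CCCC)(CCCC)CCCC | starting material
20 | 7-bromo-1-(ArCO)-8,8-dimethyl-5-(epoxy-Lav)bicyclo[3.3.1]nonane-4,9-dione (not isolated; C7 undefined) | C=C(C)[C@H](CC3OC3(C)C)C[C@]12CC(Br)C(C)(C)[C@](C(=O)c3ccc(O[Si](C(C)C)(C(C)C)C(C)C)c(O[Si](C(C)C)(C(C)C)C(C)C)c3)(C1=O)CCC2=O | intermediate
21 | 7-exo-allyl-1-(ArCO)-8,8-dimethyl-5-(epoxy-Lav)bicyclo[3.3.1]nonane-4,9-dione | C=C(C)[C@H](CC3OC3(C)C)C[C@]12C[C@H](CC=C)C(C)(C)[C@](C(=O)c3ccc(O[Si](C(C)C)(C(C)C)C(C)C)c(O[Si](C(C)C)(C(C)C)C(C)C)c3)(C1=O)CCC2=O | intermediate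
22 | 7-exo-allyl-1-(ArCO)-8,8-dimethyl-5-Lav-bicyclo[3.3.1]nonane-4,9-dione | C=C(C)[C@H](CC=C(C)C)C[C@]12C[C@H](CC=C)C(C)(C)[C@](C(=O)c3ccc(O[Si](C(C)C)(C(C)C)C(C)C)c(O[Si](C(C)C)(C(C)C)C(C)C)c3)(C1=O)CCC2=O | intermediate
23 | 1-(ArCO)-8,8-dimethyl-7-exo-(3-methylbut-2-en-1-yl)-5-Lav-bicyclo[3.3.1]nonane-4,9-dione | C=C(C)[C@H](CC=C(C)C)C[C@]12C[C@H](CC=C(C)C)C(C)(C)[C@](C(=O)c3ccc(O[Si](C(C)C)(C(C)C)C(C)C)c(O[Si](C(C)C)(C(C)C)C(C)C)c3)(C1=O)CCC2=O | intermediate
24 | 1-(ArCO)-8,8-dimethyl-7-exo-(3-methylbut-2-en-1-yl)-5-Lav-bicyclo[3.3.1]non-2-ene-4,9-dione | C=C(C)[C@H](CC=C(C)C)C[C@]12C[C@H](CC=C(C)C)C(C)(C)[C@](C(=O)c3ccc(O[Si](C(C)C)(C(C)C)C(C)C)c(O[Si](C(C)C)(C(C)C)C(C)C)c3)(C1=O)C=CC2=O | intermediate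
25 | 2-(4,4,5,5-tetramethyl-1,3,2-dioxaborolan-2-yl) derivative of 23 (not isolated; C2 undefined) | C=C(C)[C@H](CC=C(C)C)C[C@]12C[C@H](CC=C(C)C)C(C)(C)[C@](C(=O)c3ccc(O[Si](C(C)C)(C(C)C)C(C)C)c(O[Si](C(C)C)(C(C)C)C(C)C)c3)(C1=O)C(B3OC(C)(C)C(C)(C)O3)CC2=O | intermediate
26 | 1-(ArCO)-2-hydroxy-8,8-dimethyl-7-exo-(3-methylbut-2-en-1-yl)-5-Lav-bicyclo[3.3.1]nonane-4,9-dione (C2 undefined) | C=C(C)[C@H](CC=C(C)C)C[C@]12C[C@H](CC=C(C)C)C(C)(C)[C@](C(=O)c3ccc(O[Si](C(C)C)(C(C)C)C(C)C)c(O[Si](C(C)C)(C(C)C)C(C)C)c3)(C1=O)C(O)CC2=O | intermediate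
27 | 1-(ArCO)-2-hydroxy-8,8-dimethyl-7-exo-(3-methylbut-2-en-1-yl)-5-Lav-bicyclo[3.3.1]non-2-ene-4,9-dione | C=C(C)[C@H](CC=C(C)C)C[C@]12C[C@H](CC=C(C)C)C(C)(C)[C@](C(=O)c3ccc(O[Si](C(C)C)(C(C)C)C(C)C)c(O[Si](C(C)C)(C(C)C)C(C)C)c3)(C1=O)C(O)=CC2=O | intermediate
28 | 1-(ArCO)-2-hydroxy-8,8-dimethyl-3,7-bis(3-methylbut-2-en-1-yl)-5-Lav-bicyclo[3.3.1]non-2-ene-4,9-dione | C=C(C)[C@H](CC=C(C)C)C[C@]12C[C@H](CC=C(C)C)C(C)(C)[C@](C(=O)c3ccc(O[Si](C(C)C)(C(C)C)C(C)C)c(O[Si](C(C)C)(C(C)C)C(C)C)c3)(C1=O)C(O)=C(CC=C(C)C)C2=O | intermediate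
29 | (1S,5R,7S)-1-(3,4-dihydroxybenzoyl)-2-hydroxy-8,8-dimethyl-3,7-bis(3-methylbut-2-en-1-yl)-5-[(2R)-5-methyl-2-(prop-1-en-2-yl)hex-4-en-1-yl]bicyclo[3.3.1]non-2-ene-4,9-dione | C=C(C)[C@H](CC=C(C)C)C[C@]12C[C@H](CC=C(C)C)C(C)(C)[C@](C(=O)c3ccc(O)c(O)c3)(C1=O)C(O)=C(CC=C(C)C)C2=O | target

Total step count: 19. Longest linear sequence: 16 steps (1, 2, 3, 4, 7, 9 to 19); steps 5, 6 and 8 are side branches.

Steps most likely to fail

1. Step 12 (carries the new-method label). The C5 radical may be consumed before it closes the ring, since closure needs the bulky arm axial. It may also close at C7 instead of C6, or the ring may reopen before the allyl transfer so that allylation occurs at C5. The fallback sets out from 18 and returns at 21, using a tin-free degenerate xanthate chain. Potassium O-ethyl xanthate in acetone at 0 °C replaces the bromine of 18 to give the C5 xanthate F1. Dilauroyl peroxide, added in portions in refluxing 1,2-dichloroethane, then runs a xanthate-transfer cyclisation, in which the C5 radical has no exit other than ring closure. This gives the ring-closed 7-(ethoxythiocarbonylthio) bicycle F2. Allyl ethyl sulfone with dilauroyl peroxide in refluxing chlorobenzene finally exchanges the xanthate for an allyl group from the exo face, giving 21.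

2. Step 9 (carries the new-method label). The enolate may be allylated on oxygen or at the unsubstituted allyl terminus instead of forming the hindered C1–C8 bond, or the catalyst may discriminate the enolate faces poorly. The fallback sets out from 12 and returns at 15. Mitsunobu O-alkylation of 12 with 3-methylbut-2-en-1-ol (PPh3, DIAD, toluene, 0 °C) gives the prenyl dienol ether F3. Heating in toluene at 110 °C brings about the Claisen rearrangement, which forms C1–C8 reliably but gives 15 together with its C1 epimer. The two are separated by preparative HPLC, at the cost of half the material.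

3. Step 13. The rhenium catalyst may act as a Lewis acid and open or rearrange the trisubstituted epoxide (hydride shift, or capture by the neighbouring isopropenyl group) instead of transferring its oxygen. The fallback sets out from 21 and returns at 22. Periodic acid in THF/water at 0 °C cleaves the epoxide to the aldehyde F4. Isopropylidenetriphenylphosphorane (from isopropyltriphenylphosphonium iodide and n-BuLi, THF, −78 °C) then rebuilds the trisubstituted alkene by a Wittig reaction, the aldehyde reacting well before the ketones, giving 22.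

Further compounds
F1 | step 12 | 2-(ethoxythiocarbonylthio)-4-(ArCO)-4-(2-methylbut-3-en-2-yl)-2-(epoxy-Lav)cyclohexane-1,3-dione | C=C(C)[C@H](CC3OC3(C)C)CC1(SC(=S)OCC)C(=O)CC[C@@](C(C)(C)C=C)(C(=O)c2ccc(O[Si](C(C)C)(C(C)C)C(C)C)c(O[Si](C(C)C)(C(C)C)C(C)C)c2)C1=O
F2 | step 12 | 7-(ethoxythiocarbonylthio)-1-(ArCO)-8,8-dimethyl-5-(epoxy-Lav)bicyclo[3.3.1]nonane-4,9-dione | C=C(C)[C@H](CC3OC3(C)C)C[C@]12CC(SC(=S)OCC)C(C)(C)[C@](C(=O)c3ccc(O[Si](C(C)C)(C(C)C)C(C)C)c(O[Si](C(C)C)(C(C)C)C(C)C)c3)(C1=O)CCC2=O
F3 | step 9 | [4-methoxy-2-(3-methylbut-2-en-1-yloxy)-3-Lav-cyclohexa-1,3-dien-1-yl](Ar)methanone | C=C(C)[C@H](CC=C(C)C)CC1=C(OC)CCC(C(=O)c2ccc(O[Si](C(C)C)(C(C)C)C(C)C)c(O[Si](C(C)C)(C(C)C)C(C)C)c2)=C1OCC=C(C)C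
F4 | step 13 | 7-exo-allyl-1-(ArCO)-8,8-dimethyl-5-[4-oxo-2-(prop-1-en-2-yl)butyl]bicyclo[3.3.1]nonane-4,9-dione (side-chain stereocentre unchanged) | C=C(C)[C@H](CC=O)C[C@]12C[C@H](CC=C)C(C)(C)[C@](C(=O)c3ccc(O[Si](C(C)C)(C(C)C)C(C)C)c(O[Si](C(C)C)(C(C)C)C(C)C)c3)(C1=O)CCC2=O
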